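## Structural features

The target is a benzofuro[2,3-b]chromen-4-one: a chromone (rings A and C) whose C2 and C3 are tied to ring B through a furan (ring D, oxygen between C2 and C2'), so C2 of ring C carries two oxygens. Ring A is a fully substituted C-methylphloroglucinol with a chelated C5 hydroxyl, a C6 methyl and a 2,2-dimethyl-2H-pyran (ring F) fused through O7 and C8. Ring B is a 1,2,4-trioxygenated benzene with a free C5' hydroxyl and a second dimethylpyran (ring E) fused through O4' and C3'. Ring E holds the only stereocentres, the adjacent carbinols C3'' (R) and C4'' (S), trans to each other.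

The fragile points are:
- the benzylic C4''–O bond, which is ortho to O2' and O4' and therefore ionises under acid, scrambling C4'' or bringing in solvent;
- the ring F alkene, which rules out hydrogenolysis and peracids once it is present;
- the hydroquinone-type ring B, which is air-sensitive as a free phenoxide.

The real difficulties are three:
- telling O5 from O8a, since both flank the acyl carbon C4a and either could close ring C (6-methyl or 8-methyl series);
- oxidising only one of two chromene-type alkenes, enantioselectively;
- closing ring D at C2 and not at C4.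

The key step exploits that C2 of ring C is a vinylogous carbonate carbon lying between the benzylic C3 and the ring A oxygen O1. It can therefore be inserted as CS2 into a deoxybenzoin and keep one sulfur as the leaving group for the furan closure. Compounds 20 and 24 map atom for atom onto the target with the (3''R,4''S) arrangement, so only protecting groups and the way to 20 were redesigned.

## Logic of the disconnections

**28 ⇐ 27.** Cut the two O–Si bonds at O3'' and O4''. The diol is unmasked last and by fluoride, so the free benzylic carbinol never meets acid. This costs one step, and the fluoride must be buffered because the product is a polyphenol.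

**27 ⇐ 26.** Cut O2'–C2 (ring D). C2 of 26 already carries a sulfur nucleofuge, so the furan closes by intramolecular addition–elimination without any redox change. Only C2 has a leaving group, so the coumestan mode through C4 is excluded. The O2' phenoxide must be generated without air.

**26 ⇐ 24.** Cut the three aryl O–CH2 acetal bonds (O5, O2', O5'). They must be cleaved without protic acid, because C4''–O is benzylic to a ring with two ortho oxygens. This is why the diol carries silyl ethers rather than acetals, which would need stronger acid.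

**24 ⇐ 20 + 21.** Cut C2–C3 and O1–C2 (ring C). The one-carbon unit 21 is stitched between the benzylic carbon and O8a. Two skeletal bonds and one ring are removed, leaving an open-chain ketone. O8a must be the only free oxygen nucleophile in 20, and C3 must be acidic enough to add to 21.

**20 ⇐ 19 ⇐ 18 + 11.** First cut O8a–Si, then C3–C1'. The benzylic bond is made by enolate arylation exactly where the bromine of 11 sits, under weak base that acetal and silyl ethers tolerate. A Friedel–Crafts acylation would destroy both and threaten C4''. Because O8a bears the only aryl silyl ether, its removal gives 20 with the regiochemistry of ring C closure already decided.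

**11 ⇐ 10 ⇐ 8 (through 9).** Cut the O–Si bonds, then C3''–O and C4''–O. Both oxygens come from one enantioselective oxygen transfer to the ring E alkene of 8, at a stage where it is the only alkene present. Anti opening at the benzylic carbon then gives the trans relation. The catalyst must control the face and the opening must proceed with inversion.

**8 ⇐ 7 ⇐ 5 + 6.** Cut C3'–C4'' and O4'–C2'' (ring E). An aryl propargyl ether rearrangement builds the pyran. The only free ortho position of 5 lies between O4' and O2', so no regiochemical alternative exists.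

**5 ⇐ 4 ⇐ 2 ⇐ 1.** Cut C1'–Br, then the O4'–aryl bond (from the formyl carbon), then the acetal ethers. Bromination para to the free hydroxyl places the future C1'. The oxygen pattern of ring B comes from cheap 1.

**18 ⇐ 17 ⇐ 16 ⇐ 15 ⇐ 14 + 6.** Cut C8–C4 and O7–C2 of ring F, then the O5 acetal, the O8a silyl ether and the O7 ether. The three hydroxyls of 14 are addressed in their natural order of reactivity: O7 (not chelated), then O8a (one ortho substituent), then O5 (flanked by methyl and acyl). C6 is blocked by methyl, so the rearrangement can only reach C8.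

**14 ⇐ 12 + 13.** Cut C4a–C4. Friedel–Crafts acylation is used here, on the symmetric triol, where acid is harmless and both free positions are equivalent.

## Other disconnections considered

**Alternative 1:** The cut goes through both C–O bonds of the diol at the stage of the complete pentacycle A2. In A2, ring F is still latent as a 7-O-(1,1-dimethylpropargyl) ether, so ring E holds the only alkene. In the forward step, the (R,R)-N,N'-bis(3,5-di-tert-butylsalicylidene)-1,2-cyclohexanediaminomanganese chloride/m-CPBA/N-methylmorpholine N-oxide system would oxidise that alkene, and aqueous acid would open the oxide at benzylic C4'' to A1.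
- In favour: the stereocentres arrive last, so no diol protection is needed and no acid-labile benzylic carbinol is carried through base, palladium and sulfur chemistry. On protecting-group economy this alternative is the better plan (two operations fewer). Keeping ring F latent solves the two-alkene problem as soundly as the order of events chosen here (equal).
- Against: face selection would have to work on a large, flat, poorly soluble heteroaromatic with a free chelated hydroxyl. The acid opening happens at a carbon that readily becomes a free cation, where anti selectivity is least secure. Ring F must then be made by thermal rearrangement in the presence of an unprotected benzylic trans-diol and an aryl acetate. Any shortfall in enantiopurity would surface on the most valuable intermediate, whereas 10 is a small diol that can be enriched.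
- Comparison: structure is equal, mechanism is riskier late, and step economy is about equal (silylation and desilylation saved, acetate handling added).

**Alternative 2:** The cut removes ring D in one stroke (C3–C1' and C2–O2'). It divides the target into the 2-morpholinochromone A4 (rings A, C, F) and the ring B/E hydroquinone A5. In the forward step, anodic oxidation of A5 gives its quinone, the enaminone carbon C3 of A4 adds, the ring re-aromatises, and the C2' hydroxyl displaces morpholine at C2 to give A3.
- In favour: it is the most convergent plan (two bonds and a ring in one operation), uses no palladium or sulfur, and the C5' hydroxyl emerges free. On step economy it is the better plan by several steps. C2 again enters at the carbonate level with a leaving group (equal in concept). The hydroquinone should oxidise well below the ring F alkene.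
- Against: nothing fixes which quinone carbon is attacked in the way the bromine of 11 fixes C1'. Deactivation of one enone arm by O4' argues for the right site but does not guarantee it. A quinone carrying a benzylic acetate at C4'' invites quinone methide formation and loss of that stereocentre. The product is itself an oxidisable hydroquinone monoether. A4 still needs the O5/O8a distinction.
- Comparison: shorter, but regiochemistry and stereochemical integrity rest on electronic preference rather than on pre-installed functional groups.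

**Alternative 3:** The cut goes through C4a–C8a of ring A. Ring A is folded from a polyketide chain masked as the 4-hydroxy-2-pyranone A7, which already carries the C4 ketone and the 2-methoxybenzofuran (rings B, D, E). In the forward step, methanolic KOH would open the lactone and the C4a carbanion of the resulting chain would attack the ester carbon (future C8a) in a Claisen condensation, aromatising to A6.
- In favour: no Friedel–Crafts step or cross-coupling is needed, the C6 methyl is built into the chain, and ring D exists from the outset with C2 at the right oxidation level. This is equal in concept to the methylsulfanyl group of 24, and better in that no sulfur is used.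
- Against: A6 has three free hydroxyls and so re-creates both selectivity problems that the chosen route settles by order of operations (O8a versus O5 for ring C, O7 versus O8a for ring F). The folding mode (Claisen at C4a versus aldol modes or re-lactonisation) is weakly controlled outside an enzyme. Hydroxide or methoxide can attack the vinylogous carbonate of the benzofuranyl ketone. The acetal-protected benzylic diol would need acid at the end. Assembling A7 is long.
- Comparison: elegant, but less predictable mechanistically and worse in step economy.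

Key step: step 15

Assumption: locants follow isoflavone numbering (rings A and C the chromone, ring B the C3 aryl, ring D the furan, ring E the diol-bearing pyran with C2''–C4'', ring F the pyran on ring A); 1, 6, 12, 13 and 21 are taken to be commercial.

## Route

Step 1
Reactants: 1 2,5-dihydroxybenzaldehyde
Product: 2 2,5-bis(methoxymethoxy)benzaldehyde
Conditions: MOMCl (3 equiv), i-Pr2NEt (4 equiv), CH2Cl2, 0 °C to reflux
Reagents that add atoms: chloromethyl methyl ether, COCCl
Why: O-alkylation of both phenols (the chelated 2-hydroxyl needs the excess and gentle heating); these aryl acetals are chosen for O2' and O5' because they survive heat, base, hypochlorite, zerovalent palladium and fluoride.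

Step 2
Reactants: 2 2,5-bis(methoxymethoxy)benzaldehyde
Product: 4 2,5-bis(methoxymethoxy)phenol, via aryl formate 3 (not isolated)
Conditions: mCPBA, NaHCO3, CH2Cl2, 0 °C to rt; then K2CO3 (cat.), MeOH, rt
Reagents that add atoms: 3-chloroperbenzoic acid, O=C(OO)c1cccc(Cl)c1
Why: Baeyer–Villiger (Dakin-type) oxidation, in which the electron-rich aryl group migrates; methanolysis of formate 3 frees the phenol oxygen that becomes O4' of ring E.

Step 3
Reactants: 4 2,5-bis(methoxymethoxy)phenol
Product: 5 4-bromo-2,5-bis(methoxymethoxy)phenol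
Conditions: NBS (1.0 equiv), MeCN, −20 to 0 °C
Reagents that add atoms: N-bromosuccinimide, O=C1CCC(=O)N1Br
Why: Electrophilic aromatic bromination para to the free hydroxyl, the strongest director; the single ortho position is crowded between two oxygens, so the bromine should mark the future C1'.

Step 4
Reactants: 5 4-bromo-2,5-bis(methoxymethoxy)phenol; 6 3-chloro-3-methylbut-1-yne
Product: 7 1-bromo-2,5-bis(methoxymethoxy)-4-[(2-methylbut-3-yn-2-yl)oxy]benzene
Conditions: DBU (1.5 equiv), CuCl2·2H2O (cat.), MeCN, 0 °C
Reagents that add atoms: none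
Why: Copper-catalysed O-propargylation of a phenol with a tertiary propargylic chloride, the standard entry to aryl 1,1-dimethylpropargyl ethers.

Step 5
Reactants: 7 1-bromo-2,5-bis(methoxymethoxy)-4-[(2-methylbut-3-yn-2-yl)oxy]benzene
Product: 8 6-bromo-5,8-bis(methoxymethoxy)-2,2-dimethyl-2H-chromene
Conditions: o-xylene, 140 °C
Reagents that add atoms: none
Why: Aromatic propargyl Claisen rearrangement, then 1,5-hydrogen shift and 6π oxa-electrocyclisation; only one ortho position is open, so ring E can only fuse at C3'/O4'.

Step 6
Reactants: 8 6-bromo-5,8-bis(methoxymethoxy)-2,2-dimethyl-2H-chromene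
Product: 10 (3R,4S)-6-bromo-5,8-bis(methoxymethoxy)-2,2-dimethylchromane-3,4-diol, via epoxide 9 (not isolated)
Conditions: (R,R)-N,N'-bis(3,5-di-tert-butylsalicylidene)-1,2-cyclohexanediaminomanganese chloride (4 mol %), 4-phenylpyridine N-oxide (20 mol %), aq. NaOCl (pH 11.3), CH2Cl2, 0 °C; then 0.5 M H2SO4, THF/H2O, 0 °C
Reagents that add atoms: sodium hypochlorite, [Na+].[O-]Cl; water, O
Why: Jacobsen–Katsuki epoxidation of a 2,2-dimethylchromene, the best substrate class for this catalyst; the (R,R) complex should deliver oxygen to the face that gives (3R,4R)-9, setting C3. Water then opens the oxide at the benzylic carbon with inversion (C3 is neopentyl and not attacked), setting C4 as S and the diol as trans.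

Step 7
Reactants: 10 (3R,4S)-6-bromo-5,8-bis(methoxymethoxy)-2,2-dimethylchromane-3,4-diol
Product: 11 (3R,4S)-6-bromo-3,4-bis(tert-butyldimethylsilyloxy)-5,8-bis(methoxymethoxy)-2,2-dimethylchromane
Conditions: TBSOTf (3 equiv), 2,6-lutidine, CH2Cl2, 0 °C to rt
Reagents that add atoms: tert-butyldimethylsilyl trifluoromethanesulfonate, CC(C)(C)[Si](C)(C)OS(=O)(=O)C(F)(F)F
Why: Silylation of both hindered secondary alcohols under buffered conditions; silyl ethers resist the later bases and leave with fluoride, so the benzylic C4''–O bond never has to face the acid that alkyl acetals would need.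

Step 8
Reactants: 12 2,4,6-trihydroxytoluene; 13 acetic acid
Product: 14 1-(2,4,6-trihydroxy-3-methylphenyl)ethan-1-one
Conditions: BF3·OEt2, 90 °C
Reagents that add atoms: none
Why: Friedel–Crafts C-acylation of a phloroglucinol with a carboxylic acid and BF3; the two free ring positions are equivalent and the product is deactivated towards a second acylation.

Step 9
Reactants: 14 1-(2,4,6-trihydroxy-3-methylphenyl)ethan-1-one; 6 3-chloro-3-methylbut-1-yne
Product: 15 1-{2,6-dihydroxy-3-methyl-4-[(2-methylbut-3-yn-2-yl)oxy]phenyl}ethan-1-one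
Conditions: 6 (1.1 equiv), DBU (1.2 equiv), CuCl2·2H2O (cat.), MeCN, −10 to 0 °C
Reagents that add atoms: none
Why: Copper-catalysed O-propargylation; the hydroxyl para to the acetyl group (future O7) is the only one not chelated and the most acidic, so one equivalent of base should ionise and alkylate it alone.

Step 10
Reactants: 15 1-{2,6-dihydroxy-3-methyl-4-[(2-methylbut-3-yn-2-yl)oxy]phenyl}ethan-1-one
Product: 16 1-{2-hydroxy-3-methyl-4-[(2-methylbut-3-yn-2-yl)oxy]-6-(triisopropylsilyloxy)phenyl}ethan-1-one
Conditions: TIPSCl (1.1 equiv), imidazole, DMF, 0 °C to rt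
Reagents that add atoms: chlorotriisopropylsilane, CC(C)[Si](Cl)(C(C)C)C(C)C
Why: Site-selective silylation: the future O8a hydroxyl has one ortho substituent, whereas the future O5 hydroxyl is flanked by methyl and acetyl and held in the stronger hydrogen bond, so the bulky chlorosilane should take the former.

Step 11
Reactants: 16 1-{2-hydroxy-3-methyl-4-[(2-methylbut-3-yn-2-yl)oxy]-6-(triisopropylsilyloxy)phenyl}ethan-1-one
Product: 17 1-{2-(methoxymethoxy)-3-methyl-4-[(2-methylbut-3-yn-2-yl)oxy]-6-(triisopropylsilyloxy)phenyl}ethan-1-one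
Conditions: NaH (1.1 equiv), THF, 0 °C; MOMCl, 0 °C to rt
Reagents that add atoms: chloromethyl methyl ether, COCCl
Why: O-alkylation of the only remaining hydroxyl; this fixes O5 as the acetal, so ring C can later close only through O8a.

Step 12
Reactants: 17 1-{2-(methoxymethoxy)-3-methyl-4-[(2-methylbut-3-yn-2-yl)oxy]-6-(triisopropylsilyloxy)phenyl}ethan-1-one
Product: 18 1-[7-(methoxymethoxy)-2,2,8-trimethyl-5-(triisopropylsilyloxy)-2H-chromen-6-yl]ethan-1-one
Conditions: o-xylene, 140 °C
Reagents that add atoms: none
Why: Propargyl Claisen rearrangement and electrocyclisation; the ortho carbon C6 is blocked by methyl, so the new C–C bond forms at C8 and the pyran closes through O7 (O8a is silylated), giving ring F with the required orientation.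

Step 13
Reactants: 18 1-[7-(methoxymethoxy)-2,2,8-trimethyl-5-(triisopropylsilyloxy)-2H-chromen-6-yl]ethan-1-one; 11 (3R,4S)-6-bromo-3,4-bis(tert-butyldimethylsilyloxy)-5,8-bis(methoxymethoxy)-2,2-dimethylchromane
Product: 19 2-[(3R,4S)-3,4-bis(tert-butyldimethylsilyloxy)-5,8-bis(methoxymethoxy)-2,2-dimethylchroman-6-yl]-1-[7-(methoxymethoxy)-2,2,8-trimethyl-5-(triisopropylsilyloxy)-2H-chromen-6-yl]ethan-1-one
Conditions: Pd2(dba)3 (2.5 mol %), XPhos (10 mol %), K3PO4 (2.5 equiv), toluene, 90 °C
Reagents that add atoms: none
Why: Palladium-catalysed α-arylation of a methyl ketone (Buchwald–Hartwig type): zerovalent palladium inserts into C–Br, the enolate binds, and reductive elimination forms C3–C1'. The hindered product should resist a second arylation, and the weak base spares acetal and silyl ethers.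

Step 14
Reactants: 19 2-[(3R,4S)-3,4-bis(tert-butyldimethylsilyloxy)-5,8-bis(methoxymethoxy)-2,2-dimethylchroman-6-yl]-1-[7-(methoxymethoxy)-2,2,8-trimethyl-5-(triisopropylsilyloxy)-2H-chromen-6-yl]ethan-1-one
Product: 20 2-[(3R,4S)-3,4-bis(tert-butyldimethylsilyloxy)-5,8-bis(methoxymethoxy)-2,2-dimethylchroman-6-yl]-1-[5-hydroxy-7-(methoxymethoxy)-2,2,8-trimethyl-2H-chromen-6-yl]ethan-1-one
Conditions: TBAF (1.1 equiv), AcOH (1.1 equiv), THF, 0 °C
Reagents that add atoms: none
Why: Fluoride cleavage of the aryl silyl ether, whose acyl-stabilised phenoxide is a far better leaving group than the alkoxides of the two hindered secondary silyl ethers; this frees O8a alone.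

Step 15
Reactants: 20 2-[(3R,4S)-3,4-bis(tert-butyldimethylsilyloxy)-5,8-bis(methoxymethoxy)-2,2-dimethylchroman-6-yl]-1-[5-hydroxy-7-(methoxymethoxy)-2,2,8-trimethyl-2H-chromen-6-yl]ethan-1-one; 21 carbon disulfide
Product: 24 3-[(3R,4S)-3,4-bis(tert-butyldimethylsilyloxy)-5,8-bis(methoxymethoxy)-2,2-dimethylchroman-6-yl]-5-(methoxymethoxy)-6,8,8-trimethyl-2-(methylsulfanyl)-4H,8H-pyrano[2,3-f]chromen-4-one, via dithiocarboxylic acid 22 (not isolated), via 2-thioxochromenone 23 (not isolated)
Conditions: KOt-Bu (3 equiv), THF, 0 °C; 21 (5 equiv), 0 °C to rt; AcOH to pH 5, 0 °C to rt (N2 sweep); then K2CO3, MeI (1.2 equiv), acetone, rt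
Reagents that add atoms: iodomethane, CI
Why: KOt-Bu removes the O8a proton and a proton at C3 (doubly activated by the ketone and ring B), and the enolate carbon adds to the carbon of 21 to give dithiocarboxylate 22, forming C2–C3. On buffering, the O8a hydroxyl adds to the thiocarbonyl carbon in a 6-exo-trig closure (the C=S bond lies outside the new ring) and the tetrahedral intermediate expels hydrogen sulfide, forming O1–C2 and ring C as thione 23. K2CO3 and MeI then alkylate the soft sulfur of the ambident thioxo-oxo anion, giving the 2-(methylsulfanyl)chromone 24. The closest known reaction is the conversion of 2-hydroxyaryl ketones, 2-hydroxydeoxybenzoins included, with CS2, base and an alkyl halide into 2-(alkylsulfanyl)chromones and isoflavones. No stereocentre is formed, and C3'' and C4'' are remote silyl-protected carbinols that base cannot epimerise. The step needs closure through O8a and not O5, which is secured because O5, O2' and O5' are acetal ethers and O8a is the only free oxygen nucleophile; S- rather than O-methylation follows from the softness of sulfur and the absence of any free phenol. C2 thus enters at its final oxidation level with a nucleofuge attached, so ring D can later close without a redox step and only at C2.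

Step 16
Reactants: 24 3-[(3R,4S)-3,4-bis(tert-butyldimethylsilyloxy)-5,8-bis(methoxymethoxy)-2,2-dimethylchroman-6-yl]-5-(methoxymethoxy)-6,8,8-trimethyl-2-(methylsulfanyl)-4H,8H-pyrano[2,3-f]chromen-4-one
Product: 26 3-[(3R,4S)-3,4-bis(tert-butyldimethylsilyloxy)-5,8-dihydroxy-2,2-dimethylchroman-6-yl]-5-hydroxy-6,8,8-trimethyl-2-(methylsulfanyl)-4H,8H-pyrano[2,3-f]chromen-4-one, via tris(trimethylsilyl) ether 25 (not isolated)
Conditions: TMSOTf (9 equiv), 2,2'-bipyridyl (12 equiv), CH2Cl2, 0 °C to rt; then H2O/THF, rt
Reagents that add atoms: none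
Why: Aryl methoxymethyl ethers are converted by the silyl triflate–bipyridyl pair into aryl trimethylsilyl ethers, which water hydrolyses; no protic acid is present, so the benzylic C4''–O bond and the alkyl silyl ethers should remain untouched.

Step 17
Reactants: 26 3-[(3R,4S)-3,4-bis(tert-butyldimethylsilyloxy)-5,8-dihydroxy-2,2-dimethylchroman-6-yl]-5-hydroxy-6,8,8-trimethyl-2-(methylsulfanyl)-4H,8H-pyrano[2,3-f]chromen-4-one
Product: 27 3'',4''-bis-O-(tert-butyldimethylsilyl) ether of CNP0351839.1
Conditions: K2CO3 (3 equiv), degassed DMF, Ar, 60 °C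
Reagents that add atoms: none
Why: Intramolecular nucleophilic vinylic substitution (addition–elimination): the O2' phenoxide adds to C2 of the vinylogous thioester and methanethiolate leaves, closing ring D in the same geometry as dibenzofuran closures by aromatic substitution. Only C2 bears a leaving group, so only the benzofuro[2,3-b]chromenone can form.

Step 18
Reactants: 27 3'',4''-bis-O-(tert-butyldimethylsilyl) ether of CNP0351839.1
Product: 28 CNP0351839.1 (target; (3''R,4''S)-trans-diol)
Conditions: TBAF (5 equiv), AcOH (5 equiv), THF, 0 to 40 °C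
Reagents that add atoms: none
Why: Buffered fluoride desilylation of the two secondary silyl ethers; Si–O cleavage leaves both C–O bonds intact, so C3'' (R) and C4'' (S) are delivered unchanged and no acid touches the benzylic carbinol.

## Compound list

1 | 2,5-dihydroxybenzaldehyde | O=Cc1cc(O)ccc1O | starting material
2 | 2,5-bis(methoxymethoxy)benzaldehyde | O=Cc1cc(OCOC)ccc1OCOC | intermediate
3 | 2,5-bis(methoxymethoxy)phenyl formate | O=COc1cc(OCOC)ccc1OCOC | intermediate (not isolated)
4 | 2,5-bis(methoxymethoxy)phenol | Oc1cc(OCOC)ccc1OCOC | intermediate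
5 | 4-bromo-2,5-bis(methoxymethoxy)phenol | Oc1cc(OCOC)c(Br)cc1OCOC | intermediate
6 | 3-chloro-3-methylbut-1-yne | C#CC(C)(C)Cl | starting material
7 | 1-bromo-2,5-bis(methoxymethoxy)-4-[(2-methylbut-3-yn-2-yl)oxy]benzene | C#CC(C)(C)Oc1cc(OCOC)c(Br)cc1OCOC | intermediate
8 | 6-bromo-5,8-bis(methoxymethoxy)-2,2-dimethyl-2H-chromene | CC1(C)C=Cc2c(OCOC)c(Br)cc(OCOC)c2O1 | intermediate
9 | (3R,4R)-6-bromo-3,4-epoxy-5,8-bis(methoxymethoxy)-2,2-dimethylchromane | CC1(C)Oc2c(OCOC)cc(Br)c(OCOC)c2[C@H]2O[C@@H]12 | intermediate (not isolated)
10 | (3R,4S)-6-bromo-5,8-bis(methoxymethoxy)-2,2-dimethylchromane-3,4-diol | COCOc1cc(Br)c(OCOC)c2c1OC(C)(C)[C@H](O)[C@H]2O | intermediate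
11 | (3R,4S)-6-bromo-3,4-bis(tert-butyldimethylsilyloxy)-5,8-bis(methoxymethoxy)-2,2-dimethylchromane | COCOc1cc(Br)c(OCOC)c2c1OC(C)(C)[C@H](O[Si](C)(C)C(C)(C)C)[C@H]2O[Si](C)(C)C(C)(C)C | intermediate
12 | 2,4,6-trihydroxytoluene | Cc1c(O)cc(O)cc1O | starting material
13 | acetic acid | CC(=O)O | starting material
14 | 1-(2,4,6-trihydroxy-3-methylphenyl)ethan-1-one | CC(=O)c1c(O)cc(O)c(C)c1O | intermediate
15 | 1-{2,6-dihydroxy-3-methyl-4-[(2-methylbut-3-yn-2-yl)oxy]phenyl}ethan-1-one | CC(=O)c1c(O)cc(OC(C)(C)C#C)c(C)c1O | intermediate
16 | 1-{2-hydroxy-3-methyl-4-[(2-methylbut-3-yn-2-yl)oxy]-6-(triisopropylsilyloxy)phenyl}ethan-1-one | CC(=O)c1c(O[Si](C(C)C)(C(C)C)C(C)C)cc(OC(C)(C)C#C)c(C)c1O | intermediate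
17 | 1-{2-(methoxymethoxy)-3-methyl-4-[(2-methylbut-3-yn-2-yl)oxy]-6-(triisopropylsilyloxy)phenyl}ethan-1-one | CC(=O)c1c(O[Si](C(C)C)(C(C)C)C(C)C)cc(OC(C)(C)C#C)c(C)c1OCOC | intermediate
18 | 1-[7-(methoxymethoxy)-2,2,8-trimethyl-5-(triisopropylsilyloxy)-2H-chromen-6-yl]ethan-1-one | CC(=O)c1c(O[Si](C(C)C)(C(C)C)C(C)C)c2C=CC(C)(C)Oc2c(C)c1OCOC | intermediate
19 | 2-[(3R,4S)-3,4-bis(tert-butyldimethylsilyloxy)-5,8-bis(methoxymethoxy)-2,2-dimethylchroman-6-yl]-1-[7-(methoxymethoxy)-2,2,8-trimethyl-5-(triisopropylsilyloxy)-2H-chromen-6-yl]ethan-1-one | Cc1c2c(c(O[Si](C(C)C)(C(C)C)C(C)C)c(C(=O)Cc3c(OCOC)c4c(c(OCOC)c3)OC(C)(C)[C@H](O[Si](C)(C)C(C)(C)C)[C@H]4O[Si](C)(C)C(C)(C)C)c1OCOC)C=CC(C)(C)O2 | intermediate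
20 | 2-[(3R,4S)-3,4-bis(tert-butyldimethylsilyloxy)-5,8-bis(methoxymethoxy)-2,2-dimethylchroman-6-yl]-1-[5-hydroxy-7-(methoxymethoxy)-2,2,8-trimethyl-2H-chromen-6-yl]ethan-1-one (deoxybenzoin, O8a free) | Cc1c2c(c(O)c(C(=O)Cc3c(OCOC)c4c(c(OCOC)c3)OC(C)(C)[C@H](O[Si](C)(C)C(C)(C)C)[C@H]4O[Si](C)(C)C(C)(C)C)c1OCOC)C=CC(C)(C)O2 | intermediate
21 | carbon disulfide | S=C=S | starting material
22 | 2-[(3R,4S)-3,4-bis(tert-butyldimethylsilyloxy)-5,8-bis(methoxymethoxy)-2,2-dimethylchroman-6-yl]-3-[5-hydroxy-7-(methoxymethoxy)-2,2,8-trimethyl-2H-chromen-6-yl]-3-oxopropanedithioic acid (present as its potassium salt; C2 of the chain enolised, configuration not defined) | Cc1c2c(c(O)c(C(=O)C(C(=S)S)c3c(OCOC)c4c(c(OCOC)c3)OC(C)(C)[C@H](O[Si](C)(C)C(C)(C)C)[C@H]4O[Si](C)(C)C(C)(C)C)c1OCOC)C=CC(C)(C)O2 | intermediate (not isolated)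
23 | 3-[(3R,4S)-3,4-bis(tert-butyldimethylsilyloxy)-5,8-bis(methoxymethoxy)-2,2-dimethylchroman-6-yl]-4-hydroxy-5-(methoxymethoxy)-6,8,8-trimethyl-2H,8H-pyrano[2,3-f]chromene-2-thione | Cc1c2c(c3oc(=S)c(-c4c(OCOC)c5c(c(OCOC)c4)OC(C)(C)[C@H](O[Si](C)(C)C(C)(C)C)[C@H]5O[Si](C)(C)C(C)(C)C)c(O)c3c1OCOC)C=CC(C)(C)O2 | intermediate (not isolated)
24 | 3-[(3R,4S)-3,4-bis(tert-butyldimethylsilyloxy)-5,8-bis(methoxymethoxy)-2,2-dimethylchroman-6-yl]-5-(methoxymethoxy)-6,8,8-trimethyl-2-(methylsulfanyl)-4H,8H-pyrano[2,3-f]chromen-4-one | Cc1c2c(c3oc(SC)c(-c4c(OCOC)c5c(c(OCOC)c4)OC(C)(C)[C@H](O[Si](C)(C)C(C)(C)C)[C@H]5O[Si](C)(C)C(C)(C)C)c(=O)c3c1OCOC)C=CC(C)(C)O2 | intermediate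
25 | 5,2',5'-tris-O-(trimethylsilyl) analogue of 24 (all three methoxymethyl groups replaced by trimethylsilyl) | Cc1c2c(c3oc(SC)c(-c4c(O[Si](C)(C)C)c5c(c(O[Si](C)(C)C)c4)OC(C)(C)[C@H](O[Si](C)(C)C(C)(C)C)[C@H]5O[Si](C)(C)C(C)(C)C)c(=O)c3c1O[Si](C)(C)C)C=CC(C)(C)O2 | intermediate (not isolated)
26 | 3-[(3R,4S)-3,4-bis(tert-butyldimethylsilyloxy)-5,8-dihydroxy-2,2-dimethylchroman-6-yl]-5-hydroxy-6,8,8-trimethyl-2-(methylsulfanyl)-4H,8H-pyrano[2,3-f]chromen-4-one | Cc1c2c(c3oc(SC)c(-c4c(O)c5c(c(O)c4)OC(C)(C)[C@H](O[Si](C)(C)C(C)(C)C)[C@H]5O[Si](C)(C)C(C)(C)C)c(=O)c3c1O)C=CC(C)(C)O2 | intermediate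
27 | 3'',4''-bis-O-(tert-butyldimethylsilyl) ether of CNP0351839.1 (rings A–F complete, (3''R,4''S)) | Cc1c2c(c3oc4oc5c6c(c(O)cc5c4c(=O)c3c1O)OC(C)(C)[C@H](O[Si](C)(C)C(C)(C)C)[C@H]6O[Si](C)(C)C(C)(C)C)C=CC(C)(C)O2 | intermediate
28 | CNP0351839.1, (3''R,4''S)-trans-diol | Cc1c2c(c3oc4oc5c6c(c(O)cc5c4c(=O)c3c1O)OC(C)(C)[C@H](O)[C@H]6O)C=CC(C)(C)O2 | target

## Step count and risks

Total: 18 steps. Longest linear sequence: 13 steps (steps 1–7 and 13–18). The ring A branch (steps 8–12) joins at step 13.

**Key step (step 15).** What may go wrong: the enolate at C3 lies between two ortho-substituted aryl groups, so its addition to 21 may be incomplete or reverse on protonation, and the acid-triggered closure with loss of hydrogen sulfide may lag behind decomposition of the dithioacid. Fallback, from 19 back to 24: 19 is treated with NaH, CS2 and MeI (2.2 equiv) in THF to give the bis(methylsulfanyl)methylene ketone (ketene dithioacetal) F1, a standard and isolable product of deoxybenzoins. Fluoride (TBAF, THF, 0 °C to rt) then frees the O8a phenoxide, which adds to the dithioacetal carbon and expels methanethiolate, closing ring C and giving 24 directly.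

**Step 13.** What may go wrong: slow enolisation of the di-ortho-substituted aryl ketone by the weak base, protodebromination of the electron-rich bromide, or loss of the aryl silyl ether at 90 °C. Fallback, from 18 back to 19: 18 is converted (LiHMDS, TMSCl, THF, −78 °C) into its trimethylsilyl enol ether F2. F2 is coupled with 11 under neutral conditions (PdCl2[P(o-tol)3]2, Bu3SnF, toluene, 100 °C) through the tin enolate formed in the flask, giving 19.

**Step 17.** What may go wrong: methanethiolate is a mediocre nucleofuge, so collapse of the adduct may be slow and the phenoxide of the hydroquinone-type ring may oxidise during prolonged heating. Fallback, from 24 back to 27: the sulfur of 24 is oxidised with (n-Pr)4N[RuO4] (cat.) and N-methylmorpholine N-oxide, which spares alkenes, to the 2-(methylsulfonyl) compound F3. The aryl acetals are removed as in step 16 to give the tri-phenol sulfone F4, which should close at room temperature on NaHCO3 with loss of methanesulfinate to give 27.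

**Step 6.** What may go wrong: face selection may be eroded by the peri substituent at C5. Separately, anti selectivity may be lost if the electron-rich benzylic carbon ionises fully before water arrives, so that water can enter from either face. A shortfall in enantiopurity would be met by recrystallising 10.

**Step 10.** What may go wrong: incomplete discrimination between the two chelated hydroxyls, or silyl transfer between them, giving the protecting-group pattern that would lead to the 8-methyl series. Fallback, from 14 back to 18, capping the two more reactive hydroxyls first: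
- 14 is dibenzylated (BnBr 2 equiv, K2CO3, acetone) to the 4,6-bis(benzyloxy) ketone F5, leaving only the methyl-flanked hydroxyl.
- F5 is alkylated there (NaH, MOMCl) to F6.
- Hydrogenolysis (H2, Pd/C, EtOAc; no alkene is present yet) gives the diol F7.
- F7 is chromenylated with 3-methylbut-2-enal and ethylenediammonium diacetate (toluene, reflux) at C8 through the non-chelated O7 to the chromenol F8.
- F8 is silylated (TIPSCl, imidazole) at its only hydroxyl to 18.

## Further compounds

F1 | step 15 | 2-[(3R,4S)-3,4-bis(tert-butyldimethylsilyloxy)-5,8-bis(methoxymethoxy)-2,2-dimethylchroman-6-yl]-1-[7-(methoxymethoxy)-2,2,8-trimethyl-5-(triisopropylsilyloxy)-2H-chromen-6-yl]-3,3-bis(methylsulfanyl)prop-2-en-1-one | Cc1c2c(c(O[Si](C(C)C)(C(C)C)C(C)C)c(C(=O)C(=C(SC)SC)c3c(OCOC)c4c(c(OCOC)c3)OC(C)(C)[C@H](O[Si](C)(C)C(C)(C)C)[C@H]4O[Si](C)(C)C(C)(C)C)c1OCOC)C=CC(C)(C)O2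
F2 | step 13 | trimethylsilyl enol ether of 18, {1-[7-(methoxymethoxy)-2,2,8-trimethyl-5-(triisopropylsilyloxy)-2H-chromen-6-yl]ethenyloxy}trimethylsilane | C=C(O[Si](C)(C)C)c1c(O[Si](C(C)C)(C(C)C)C(C)C)c2C=CC(C)(C)Oc2c(C)c1OCOC
F3 | step 17 | 2-(methylsulfonyl) analogue of 24 | Cc1c2c(c3oc(S(C)(=O)=O)c(-c4c(OCOC)c5c(c(OCOC)c4)OC(C)(C)[C@H](O[Si](C)(C)C(C)(C)C)[C@H]5O[Si](C)(C)C(C)(C)C)c(=O)c3c1OCOC)C=CC(C)(C)O2
F4 | step 17 | 2-(methylsulfonyl) analogue of 26 | Cc1c2c(c3oc(S(C)(=O)=O)c(-c4c(O)c5c(c(O)c4)OC(C)(C)[C@H](O[Si](C)(C)C(C)(C)C)[C@H]5O[Si](C)(C)C(C)(C)C)c(=O)c3c1O)C=CC(C)(C)O2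
F5 | step 10 | 1-[4,6-bis(benzyloxy)-2-hydroxy-3-methylphenyl]ethan-1-one | CC(=O)c1c(O)c(C)c(OCc2ccccc2)cc1OCc1ccccc1
F6 | step 10 | 1-[4,6-bis(benzyloxy)-2-(methoxymethoxy)-3-methylphenyl]ethan-1-one | CC(=O)c1c(OCOC)c(C)c(OCc2ccccc2)cc1OCc1ccccc1
F7 | step 10 | 1-[4,6-dihydroxy-2-(methoxymethoxy)-3-methylphenyl]ethan-1-one | CC(=O)c1c(OCOC)c(C)c(O)cc1O
F8 | step 10 | 1-[5-hydroxy-7-(methoxymethoxy)-2,2,8-trimethyl-2H-chromen-6-yl]ethan-1-one | CC(=O)c1c(O)c2C=CC(C)(C)Oc2c(C)c1OCOC
A1 | alternative 1 | (3''R,4''S)-trans-diol of the pentacyclic core, 5'-acetate, 7-O-(2-methylbut-3-yn-2-yl) ether | Cc1c(OC(C)(C)C#C)cc2oc3oc4c5c(c(OC(C)=O)cc4c3c(=O)c2c1O)OC(C)(C)[C@H](O)[C@H]5O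
A2 | alternative 1 | pentacyclic core with the ring E alkene, 5'-acetate, 7-O-(2-methylbut-3-yn-2-yl) ether | Cc1c(OC(C)(C)C#C)cc2oc3oc4c5c(c(OC(C)=O)cc4c3c(=O)c2c1O)OC(C)(C)C=C5
A3 | alternative 2 | 3'',4''-diacetate of the target | Cc1c2c(c3oc4oc5c6c(c(O)cc5c4c(=O)c3c1O)OC(C)(C)[C@H](OC(C)=O)[C@H]6OC(C)=O)C=CC(C)(C)O2
A4 | alternative 2 | 5-hydroxy-6,8,8-trimethyl-2-(morpholin-4-yl)-4H,8H-pyrano[2,3-f]chromen-4-one | Cc1c2c(c3oc(N4CCOCC4)cc(=O)c3c1O)C=CC(C)(C)O2
A5 | alternative 2 | (3R,4S)-5,8-dihydroxy-2,2-dimethylchromane-3,4-diyl diacetate | Oc1ccc(O)c2c1OC(C)(C)[C@H](OC(C)=O)[C@H]2OC(C)=O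
A6 | alternative 3 | (2,4,6-trihydroxy-3-methylphenyl) 2-methoxybenzofuran-3-yl ketone of rings B, D, E, tris(methoxymethyl) ether | Cc1c(O)cc(O)c(C(=O)c2c(OC)oc3c4c(c(OCOC)cc23)OC(C)(C)[C@H](OCOC)[C@H]4OCOC)c1O
A7 | alternative 3 | 4-hydroxy-5-methyl-6-[2-oxo-2-(2-methoxybenzofuran-3-yl)ethyl]-2H-pyran-2-one of rings B, D, E, tris(methoxymethyl) ether | O=c1cc(O)c(C)c(CC(=O)c2c(OC)oc3c4c(c(OCOC)cc23)OC(C)(C)[C@H](OCOC)[C@H]4OCOC)o1
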